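**Retrosynthetic overview**
1. Feature: ring B (the 1,4-dioxane ring) has oxygen on both sp3 carbons. The O on Cα (the carbon bearing the ring C aryl group) is bound to the ring A carbon meta to the propenyl chain. The O on Cβ (the carbon bearing CH2OH) is bound to the ring A carbon para to the chain and next to OMe. Aryl and CH2OH are cis (Cα S, Cβ R).
2. Target 17 ⇐ triol cinnamate 15 (ester reduction) ⇐ tri-MOM cinnamate 14 (MOM removal) ⇐ aldehyde 12 (Wittig).
3. Ring B of 12 ⇐ Cα–O bond (phenoxide opening of a trans aryl epoxide, inversion) plus aryl C–O(β) bond (CuI-catalysed O-arylation at C–Br, retention) ⇐ (2R,3R)-epoxide 8 + ortho-bromophenol 10.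
4. 8 ⇐ Sharpless epoxidation of (E)-allylic alcohol 6 ⇐ Horner–Wadsworth–Emmons and i-Bu2AlH reduction from bis-MOM 5-hydroxyvanillin; 10 ⇐ monodemethylation of 9.
5. Ring order: rings A and C are bought as arenes, the oxirane (step 4) is a sacrificial ring, and ring B is the only ring of the target that is built (step 7).

Key step: step 7

Assumption: compounds 1, 3, 9 and 13 are taken as commercial; the target SMILES is read as Cα (S), Cβ (R), which is the cis-2,3-disubstituted ring B.

**Step 1**
Reactants: 1 5-hydroxyvanillin (3,4-dihydroxy-5-methoxybenzaldehyde)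
Product: 2 3-methoxy-4,5-bis(methoxymethoxy)benzaldehyde
Conditions: MOMCl (3 equiv), i-Pr2NEt (4 equiv), CH2Cl2, 0 °C → rt
Reagents that add atoms: chloromethyl methyl ether (MOMCl), COCCl
Why: O-alkylation of both phenols by the reactive α-chloro ether (MOM protection) should go to completion with excess amine base and masks the catechol against the basic, reducing and copper-mediated steps ahead.

**Step 2**
Reactants: 2 3-methoxy-4,5-bis(methoxymethoxy)benzaldehyde; 3 triethyl phosphonoacetate
Product: 4 ethyl (E)-3-[3-methoxy-4,5-bis(methoxymethoxy)phenyl]prop-2-enoate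
Conditions: NaH, THF, 0 °C → rt
Reagents that add atoms: none
Why: Horner–Wadsworth–Emmons olefination of a non-enolisable aryl aldehyde with a stabilised phosphonate anion should give the (E)-cinnamate through the thermodynamically favoured oxaphosphetane.

**Step 3**
Reactants: 4 ethyl (E)-3-[3-methoxy-4,5-bis(methoxymethoxy)phenyl]prop-2-enoate
Product: 6 (E)-3-[3-methoxy-4,5-bis(methoxymethoxy)phenyl]prop-2-en-1-ol, via cinnamaldehyde 5 (not isolated)
Conditions: i-Bu2AlH (2.5 equiv), CH2Cl2, −78 → 0 °C; aq. KNaC4H4O6 (potassium sodium tartrate)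
Reagents that add atoms: none
Why: i-Bu2AlH reduces conjugated esters by 1,2-hydride delivery only, so the (E)-allylic alcohol should form without touching the alkene or the MOM acetals.

**Step 4**
Reactants: 6 (E)-3-[3-methoxy-4,5-bis(methoxymethoxy)phenyl]prop-2-en-1-ol
Product: 7 [(2R,3R)-3-[3-methoxy-4,5-bis(methoxymethoxy)phenyl]oxiran-2-yl]methanol
Conditions: Ti(OiPr)4 (10 mol%), D-(−)-diethyl tartrate (12 mol%), t-BuOOH (2 equiv, anhydrous), 4 Å MS, CH2Cl2, −20 °C; NaOH/brine work-up at 0 °C
Reagents that add atoms: tert-butyl hydroperoxide, CC(C)(C)OO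
Why: Sharpless asymmetric epoxidation, in which the titanium D-(−)-tartrate complex delivers oxygen to the alkene face that gives the (2R,3R)-epoxy alcohol (mirror image of the (2S,3S) outcome of (E)-3-aryl allylic alcohols with L-(+)-tartrate), sets both stereocentres by reagent control, while catalytic loading, sieves and a basic work-up limit acid-promoted opening of the electron-rich epoxide.

**Step 5**
Reactants: 7 [(2R,3R)-3-[3-methoxy-4,5-bis(methoxymethoxy)phenyl]oxiran-2-yl]methanol
Product: 8 (2R,3R)-2-[(methoxymethoxy)methyl]-3-[3-methoxy-4,5-bis(methoxymethoxy)phenyl]oxirane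
Conditions: MOMCl (2 equiv), i-Pr2NEt (4 equiv), CH2Cl2, 0 °C → rt
Reagents that add atoms: chloromethyl methyl ether (MOMCl), COCCl
Why: MOM protection under amine-buffered conditions etherifies the primary alcohol without forming an alkoxide, so Payne rearrangement is avoided and the later Cβ alkoxide has no migrating group next to it.

**Step 6**
Reactants: 9 4-bromo-3,5-dimethoxybenzaldehyde
Product: 10 4-bromo-3-hydroxy-5-methoxybenzaldehyde
Conditions: BBr3 (1.1 equiv), CH2Cl2, −78 → 0 °C; H2O
Reagents that add atoms: none
Why: Lewis-acid cleavage of an aryl methyl ether (BBr3 demethylation) on a substrate with two equivalent OMe groups should, with about one equivalent of reagent at low temperature, stop mainly at the monophenol, which is separated from diol and unchanged 9 by its acidity.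

**Step 7**
Reactants: 8 (2R,3R)-2-[(methoxymethoxy)methyl]-3-[3-methoxy-4,5-bis(methoxymethoxy)phenyl]oxirane; 10 4-bromo-3-hydroxy-5-methoxybenzaldehyde
Product: 12 (2R,3S)-8-methoxy-2-[(methoxymethoxy)methyl]-3-[3-methoxy-4,5-bis(methoxymethoxy)phenyl]-2,3-dihydro-1,4-benzodioxine-6-carbaldehyde, via ring-opened bromoaryl ether alkoxide 11 (not isolated)
Conditions: Cs2CO3 (2.5 equiv), DMF, 90 °C; then CuI (10 mol%), 3,4,7,8-tetramethyl-1,10-phenanthroline (20 mol%), 110 °C, argon
Reagents that add atoms: none
Why: Cs2CO3 deprotonates 10 and the phenoxide attacks epoxide 8 by SN2 at benzylic Cα, releasing the ring strain and freeing the Cβ alkoxide 11; monovalent copper bound to this alkoxide then inserts into the neighbouring C–Br bond (para to the aldehyde) and C–O reductive elimination from the trivalent copper intermediate forms the aryl–O bond. The closest known reaction type is the one-pot opening of epoxides by ortho-halophenols followed by Ullmann-type intramolecular O-arylation to 2,3-dihydro-1,4-benzodioxines. Ring B closes as a six-membered ring by intramolecular aryl–O coupling through a seven-membered copper chelate, the only ring size that the ortho relationship of ether oxygen and bromide allows. The new stereocentre Cα (S) is controlled by the epoxide, since backside attack inverts the (R) benzylic carbon, while Cβ keeps its C–O bond and stays (R), so the trans epoxide gives the cis ring. The step needs benzylic regioselectivity, secured by the electron-rich aryl group that activates Cα and by the CH2OMOM group that deactivates Cβ inductively and sterically, and it needs a clean SN2 course, secured by running the opening with Cs2CO3 alone before CuI is added. The MOM ethers block Payne migration and quinone methide formation, and the position of the bromide between the phenol oxygen and OMe fixes which ring A carbon receives the Cβ oxygen.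

**Step 8**
Reactants: 12 (2R,3S)-8-methoxy-2-[(methoxymethoxy)methyl]-3-[3-methoxy-4,5-bis(methoxymethoxy)phenyl]-2,3-dihydro-1,4-benzodioxine-6-carbaldehyde; 13 methyl (triphenylphosphoranylidene)acetate
Product: 14 methyl (E)-3-{(2R,3S)-8-methoxy-2-[(methoxymethoxy)methyl]-3-[3-methoxy-4,5-bis(methoxymethoxy)phenyl]-2,3-dihydro-1,4-benzodioxin-6-yl}prop-2-enoate
Conditions: toluene, 80 °C
Reagents that add atoms: none
Why: Wittig olefination with a stabilised ylide is reversible at the betaine stage and should give the (E)-cinnamate under neutral conditions that leave both ring B stereocentres untouched.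

**Step 9**
Reactants: 14 methyl (E)-3-{(2R,3S)-8-methoxy-2-[(methoxymethoxy)methyl]-3-[3-methoxy-4,5-bis(methoxymethoxy)phenyl]-2,3-dihydro-1,4-benzodioxin-6-yl}prop-2-enoate
Product: 15 methyl (E)-3-[(2R,3S)-3-(3,4-dihydroxy-5-methoxyphenyl)-2-(hydroxymethyl)-8-methoxy-2,3-dihydro-1,4-benzodioxin-6-yl]prop-2-enoate
Conditions: HCl (1.25 M in MeOH), MeOH/THF, rt → 40 °C
Reagents that add atoms: none
Why: Acid-catalysed acetal exchange with methanol removes all three MOM groups as dimethoxymethane at the ester stage, where no acid-labile allylic alcohol is present, the methyl ester matches the solvent, and the benzodioxane ring is expected to tolerate dilute acid.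

**Step 10**
Reactants: 15 methyl (E)-3-[(2R,3S)-3-(3,4-dihydroxy-5-methoxyphenyl)-2-(hydroxymethyl)-8-methoxy-2,3-dihydro-1,4-benzodioxin-6-yl]prop-2-enoate
Product: 17 CNP0174261.1 (target) 5-[(2S,3R)-3-(hydroxymethyl)-7-[(E)-3-hydroxyprop-1-enyl]-5-methoxy-2,3-dihydro-1,4-benzodioxin-2-yl]-3-methoxybenzene-1,2-diol, via enal 16 (not isolated)
Conditions: i-Bu2AlH (7 equiv), THF, −78 → 0 °C; MeOH quench, degassed aq. KNaC4H4O6 (potassium sodium tartrate)
Reagents that add atoms: none
Why: After the three acidic OH groups are consumed as aluminium alkoxides, excess i-Bu2AlH reduces the conjugated ester by 1,2-addition to the (E)-allylic alcohol, the standard reduction of hydroxycinnamate esters that carry free phenols, without affecting the stereocentres.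

**Compound list**
1 | 5-hydroxyvanillin (3,4-dihydroxy-5-methoxybenzaldehyde) | COc1cc(C=O)cc(O)c1O | starting material
2 | 3-methoxy-4,5-bis(methoxymethoxy)benzaldehyde | COc1cc(C=O)cc(OCOC)c1OCOC | intermediate
3 | triethyl phosphonoacetate | CCOC(=O)CP(=O)(OCC)OCC | starting material
4 | ethyl (E)-3-[3-methoxy-4,5-bis(methoxymethoxy)phenyl]prop-2-enoate | CCOC(=O)/C=C/c1cc(OC)c(OCOC)c(OCOC)c1 | intermediate
5 | (E)-3-[3-methoxy-4,5-bis(methoxymethoxy)phenyl]prop-2-enal (formed in the flask in step 3, not isolated) | O=C/C=C/c1cc(OC)c(OCOC)c(OCOC)c1 | intermediate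
6 | (E)-3-[3-methoxy-4,5-bis(methoxymethoxy)phenyl]prop-2-en-1-ol | OC/C=C/c1cc(OC)c(OCOC)c(OCOC)c1 | intermediate
7 | [(2R,3R)-3-[3-methoxy-4,5-bis(methoxymethoxy)phenyl]oxiran-2-yl]methanol (trans epoxide) | COc1cc([C@@H]2[C@@H](CO)O2)cc(OCOC)c1OCOC | intermediate
8 | (2R,3R)-2-[(methoxymethoxy)methyl]-3-[3-methoxy-4,5-bis(methoxymethoxy)phenyl]oxirane (trans epoxide) | COc1cc([C@@H]2[C@@H](COCOC)O2)cc(OCOC)c1OCOC | intermediate
9 | 4-bromo-3,5-dimethoxybenzaldehyde | COc1cc(C=O)cc(OC)c1Br | starting material
10 | 4-bromo-3-hydroxy-5-methoxybenzaldehyde | O=Cc1cc(O)c(Br)c(OC)c1 | intermediate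
11 | 4-bromo-3-{(1S,2R)-2-hydroxy-3-(methoxymethoxy)-1-[3-methoxy-4,5-bis(methoxymethoxy)phenyl]propoxy}-5-methoxybenzaldehyde (present as its caesium alkoxide in step 7, not isolated) | COc1cc([C@H](Oc2cc(C=O)cc(OC)c2Br)[C@H](O)COCOC)cc(OCOC)c1OCOC | intermediate
12 | (2R,3S)-8-methoxy-2-[(methoxymethoxy)methyl]-3-[3-methoxy-4,5-bis(methoxymethoxy)phenyl]-2,3-dihydro-1,4-benzodioxine-6-carbaldehyde (cis; Cα S, Cβ R) | COc1cc([C@@H]2Oc3cc(C=O)cc(OC)c3O[C@@H]2COCOC)cc(OCOC)c1OCOC | intermediate
13 | methyl (triphenylphosphoranylidene)acetate | COC(=O)C=P(c1ccccc1)(c1ccccc1)c1ccccc1 | starting material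
14 | methyl (E)-3-{(2R,3S)-8-methoxy-2-[(methoxymethoxy)methyl]-3-[3-methoxy-4,5-bis(methoxymethoxy)phenyl]-2,3-dihydro-1,4-benzodioxin-6-yl}prop-2-enoate (cis) | COc1cc([C@@H]2Oc3cc(/C=C/C(=O)OC)cc(OC)c3O[C@@H]2COCOC)cc(OCOC)c1OCOC | intermediate
15 | methyl (E)-3-[(2R,3S)-3-(3,4-dihydroxy-5-methoxyphenyl)-2-(hydroxymethyl)-8-methoxy-2,3-dihydro-1,4-benzodioxin-6-yl]prop-2-enoate (cis) | COc1cc([C@@H]2Oc3cc(/C=C/C(=O)OC)cc(OC)c3O[C@@H]2CO)cc(O)c1O | intermediate
16 | (E)-3-[(2R,3S)-3-(3,4-dihydroxy-5-methoxyphenyl)-2-(hydroxymethyl)-8-methoxy-2,3-dihydro-1,4-benzodioxin-6-yl]prop-2-enal (formed in the flask in step 10, not isolated) | COc1cc([C@@H]2Oc3cc(/C=C/C=O)cc(OC)c3O[C@@H]2CO)cc(O)c1O | intermediate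
17 | CNP0174261.1, 5-[(2S,3R)-3-(hydroxymethyl)-7-[(E)-3-hydroxyprop-1-enyl]-5-methoxy-2,3-dihydro-1,4-benzodioxin-2-yl]-3-methoxybenzene-1,2-diol (cis; Cα S, Cβ R) | COc1cc([C@@H]2Oc3cc(/C=C/CO)cc(OC)c3O[C@@H]2CO)cc(O)c1O | target

**Step count**
Total steps: 10. Longest linear sequence: 9 steps (steps 1, 2, 3, 4, 5, 7, 8, 9, 10); step 6 is the one-step branch to the bromophenol.

**Steps most likely to fail**

Step 7. After the opening, the O-arylation at a bromide flanked by two ortho oxygen substituents may stall or be overtaken by reductive loss of bromine and by degradation of the aldehyde at 110 °C. The opening may also lose regio- or stereo-fidelity if copper acts as a Lewis acid on the epoxide. Fallback: the two events are decoupled. Setting out from 8 and 10, the opening is run alone (Cs2CO3, DMF, 80 °C) and the bromo alcohol 11 is isolated after aqueous work-up. Ring B is then closed in a separate palladium-catalysed intramolecular C–O coupling (Pd(OAc)2, 2-(di-tert-butylphosphino)-1,1'-binaphthyl, Cs2CO3, toluene, 70 °C). Here oxidative addition of zerovalent palladium into the para-formyl aryl bromide and C–O reductive elimination from a divalent palladium alkoxide carrying a bulky phosphine replace the copper cycle, again with retention at Cβ. The route is rejoined at 12; this fallback makes no compound outside the list (F0).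

Step 4. The titanium Lewis acid may open the electron-rich benzylic epoxide during the reaction or the work-up, with loss of material and of enantiomeric purity. Fallback: setting out from 6, the alcohol is first protected (MOMCl, i-Pr2NEt, CH2Cl2) to give (E)-3-methoxy-4,5-bis(methoxymethoxy)-1-[3-(methoxymethoxy)prop-1-enyl]benzene F1. F1 is then epoxidised by Shi epoxidation with the dioxirane formed from the D-fructose-derived ketone 1,2:4,5-di-O-isopropylidene-β-D-erythro-2,3-hexodiulo-2,6-pyranose and KHSO5 (K2CO3 buffer, MeCN/dimethoxymethane/H2O, 0 °C). This catalyst is expected to give the (R,R)-epoxide from (E)-β-substituted styrenes under basic, Lewis-acid-free conditions. The route is rejoined directly at 8.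

Step 6. Control between single and double demethylation may be poor, and BBr3 may attack the aldehyde. Fallback: setting out from 9, the aldehyde is masked (ethylene glycol, p-TsOH cat., toluene, reflux with water removal) as 2-(4-bromo-3,5-dimethoxyphenyl)-1,3-dioxolane F2. Nucleophilic demethylation with NaSEt in DMF at 120 °C then should give 2-bromo-5-(1,3-dioxolan-2-yl)-3-methoxyphenol F3. This SN2 demethylation stops after one methyl group because the phenoxide formed deactivates the ring, and the acetal removes the para-carbonyl activation that would invite thiolate substitution of the bromide. Acetal hydrolysis (1 M HCl, THF, rt) rejoins the route at 10.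

**Further compounds**
F0 | step 7 | none | none
F1 | step 4 | (E)-3-methoxy-4,5-bis(methoxymethoxy)-1-[3-(methoxymethoxy)prop-1-enyl]benzene | COCOC/C=C/c1cc(OC)c(OCOC)c(OCOC)c1
F2 | step 6 | 2-(4-bromo-3,5-dimethoxyphenyl)-1,3-dioxolane | COc1cc(C2OCCO2)cc(OC)c1Br
F3 | step 6 | 2-bromo-5-(1,3-dioxolan-2-yl)-3-methoxyphenol | COc1cc(C2OCCO2)cc(O)c1Br
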